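## Retrosynthetic overview

1. Target 23 ← O-demethylation of 21 ← Pd-catalysed benzylation (bromide 19) of the (E)-alkenylalane made by Zr-catalysed methylalumination of alkyne 18; this sets the E-trisubstituted alkene.
2. Alkyne 18 ← bicyclic alcohol 13 by three-carbon homologation (triflate plus the propargyl anion of 14).
3. Alcohol 13 (second ring, the oxygen bridge) ← transannular SN1 etherification of triol 12; its secondary oxygen comes from Baeyer–Villiger cleavage of cyclobutanone 9.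
4. Cyclobutanone 9 (first ring, the six-membered carbocycle, CH–CMe2 bond) ← intramolecular ketene–alkene [2+2] cycloaddition of the ketene from acid 6.
5. Acid 6 ← (R)-(−)-linalool 1, which supplies all ten carbons of the bicyclic unit and the only bought stereocentre.

Assumption: (R)-(−)-linalool of high ee is used, and the minor diastereomer of step 4 is removed by chromatography, so enantiopurity rests on the bought centre alone.

## Route

Step 1
Reactants: 1 (R)-(−)-linalool
Product: 2 triethyl{[(3R)-3,7-dimethylocta-1,6-dien-3-yl]oxy}silane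
Conditions: Et3SiOTf, 2,6-lutidine, CH2Cl2, −78 → 0 °C
Reagents that add atoms: triethylsilyl trifluoromethanesulfonate, CC[Si](CC)(CC)OS(=O)(=O)C(F)(F)F
Why: Silylation of the hindered tertiary alcohol with the silyl triflate masks it as a group that survives base, hydride and peracid yet ionises later under acid, and leaves the stereocentre untouched.

Step 2
Reactants: 2 triethyl{[(3R)-3,7-dimethylocta-1,6-dien-3-yl]oxy}silane
Product: 4 (3R)-3,7-dimethyl-3-[(triethylsilyl)oxy]oct-6-en-1-ol, via alkylborane 3 (not isolated)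
Conditions: 9-BBN, THF, 0 °C → rt; then NaOH, H2O2, 0 °C
Reagents that add atoms: hydrogen peroxide, OO
Why: Hydroboration–oxidation with 9-BBN is selective for the monosubstituted vinyl group over the trisubstituted alkene and gives the anti-Markovnikov primary alcohol.

Step 3
Reactants: 4 (3R)-3,7-dimethyl-3-[(triethylsilyl)oxy]oct-6-en-1-ol
Product: 6 (3R)-3,7-dimethyl-3-[(triethylsilyl)oxy]oct-6-enoic acid, via aldehyde 5 (not isolated)
Conditions: TEMPO (cat.), PhI(OAc)2, MeCN/aq. pH 7 buffer, rt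
Reagents that add atoms: water, O
Why: The nitroxyl/hypervalent-iodine oxidation takes the primary alcohol through the aldehyde hydrate to the acid without touching the trisubstituted alkene or the silyl ether.

Step 4
Reactants: 6 (3R)-3,7-dimethyl-3-[(triethylsilyl)oxy]oct-6-enoic acid
Product: 9 (1R,2R,5R)-2,7,7-trimethyl-2-[(triethylsilyl)oxy]bicyclo[3.1.1]heptan-6-one, via acid chloride 7 (not isolated), via ketene 8 (not isolated)
Conditions: Me2C=C(Cl)NMe2, CH2Cl2, rt; then slow addition to Et3N, toluene, 110 °C, high dilution; minor diastereomer removed by chromatography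
Reagents that add atoms: none
Why: In this Snider-type intramolecular ketene–alkene [2+2] cycloaddition the ketene carbonyl carbon bonds to the less substituted alkene carbon and the ketene α-carbon to the CMe2 carbon, which closes the six-membered carbocycle; the bought carbinol centre sets both new bridgehead centres by placing the smaller OSiEt3 group, not CH3, syn to the gem-dimethyl bridge (a modest preference, about 3–4:1, is expected).

Step 5
Reactants: 9 (1R,2R,5R)-2,7,7-trimethyl-2-[(triethylsilyl)oxy]bicyclo[3.1.1]heptan-6-one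
Product: 10 (1R,2R,5R)-2,8,8-trimethyl-2-[(triethylsilyl)oxy]-6-oxabicyclo[3.2.1]octan-7-one
Conditions: mCPBA, NaHCO3, CH2Cl2, 0 °C → rt
Reagents that add atoms: 3-chloroperbenzoic acid, OOC(=O)c1cccc(Cl)c1
Why: In the Baeyer–Villiger oxidation of the strained cyclobutanone the bridgehead remote from the electron-withdrawing β-silyloxy group migrates with retention, so oxygen ends up on the carbon next to CMe2, cis to the carboxyl carbon.

Step 6
Reactants: 10 (1R,2R,5R)-2,8,8-trimethyl-2-[(triethylsilyl)oxy]-6-oxabicyclo[3.2.1]octan-7-one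
Product: 11 (1R,3S,4R)-3-(hydroxymethyl)-2,2,4-trimethyl-4-[(triethylsilyl)oxy]cyclohexan-1-ol
Conditions: LiAlH4, THF, 0 °C
Reagents that add atoms: none
Why: Hydride reduction opens the lactone to the primary and secondary alcohols, which stay cis to each other because no stereocentre is touched.

Step 7
Reactants: 11 (1R,3S,4R)-3-(hydroxymethyl)-2,2,4-trimethyl-4-[(triethylsilyl)oxy]cyclohexan-1-ol
Product: 13 [(1S,2S,4R)-1,3,3-trimethyl-7-oxabicyclo[2.2.1]heptan-2-yl]methanol, via triol 12 (not isolated)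
Conditions: TsOH·H2O (cat.), wet CH2Cl2, rt
Reagents that add atoms: none
Why: Acid removes the silyl group and ionises the tertiary carbinol, and the 1,4-related secondary hydroxyl captures the cation across the ring (SN1 etherification, as in terpin → 1,4-cineole), so the methyl-bearing bridgehead is re-formed on the face fixed by the secondary C–O centre and the hydroxymethyl group ends up exo.

Step 8
Reactants: 13 [(1S,2S,4R)-1,3,3-trimethyl-7-oxabicyclo[2.2.1]heptan-2-yl]methanol; 14 1-(trimethylsilyl)propyne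
Product: 18 (1S,2R,4R)-2-(but-3-yn-1-yl)-1,3,3-trimethyl-7-oxabicyclo[2.2.1]heptane, via triflate 15 (not isolated), via lithiated silylpropyne 16 (not isolated), via silylalkyne 17 (not isolated)
Conditions: 13, nBuLi, Et2O, −78 °C, then Tf2O; 14, nBuLi, THF, −78 → 0 °C; combine, DMPU, −78 → 0 °C; then K2CO3, MeOH, rt
Reagents that add atoms: none
Why: The primary triflate is displaced in an SN2 alkylation by the propargylic carbanion at its CH2 terminus, and methanolysis of the C–Si bond then frees the terminal alkyne; no stereocentre is involved.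

Step 9
Reactants: 18 (1S,2R,4R)-2-(but-3-yn-1-yl)-1,3,3-trimethyl-7-oxabicyclo[2.2.1]heptane; 19 methyl 3-(bromomethyl)-4-methoxybenzoate
Product: 21 methyl 4-methoxy-3-{(2E)-3-methyl-5-[(1S,2R,4R)-1,3,3-trimethyl-7-oxabicyclo[2.2.1]heptan-2-yl]pent-2-en-1-yl}benzoate, via alkenylalane 20 (not isolated)
Conditions: Me3Al, Cp2ZrCl2 (cat.), CH2Cl2, 0 °C → rt; then 19, Pd(PPh3)4 (cat.), THF, rt
Reagents that add atoms: trimethylaluminium, C[Al](C)C
Why: Negishi zirconium-catalysed carboalumination adds CH3 and Al syn across the terminal alkyne with methyl on the internal carbon, and the Pd-catalysed cross-coupling with the benzylic bromide keeps that geometry, which gives the E-alkene.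

Step 10
Reactants: 21 methyl 4-methoxy-3-{(2E)-3-methyl-5-[(1S,2R,4R)-1,3,3-trimethyl-7-oxabicyclo[2.2.1]heptan-2-yl]pent-2-en-1-yl}benzoate
Product: 23 4-hydroxy-3-{(2E)-3-methyl-5-[(1S,2R,4R)-1,3,3-trimethyl-7-oxabicyclo[2.2.1]heptan-2-yl]pent-2-en-1-yl}benzoic acid, via methoxy acid 22 (not isolated)
Conditions: NaSEt, DMF, 120 °C; then aq. HCl
Reagents that add atoms: none
Why: Ethanethiolate removes both O-methyl groups by SN2 attack at carbon (ester first, then the aryl ether) under non-acidic conditions that leave the bridged trialkyl ether and the alkene untouched.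

## Compound list

1 | (R)-(−)-linalool, (3R)-3,7-dimethylocta-1,6-dien-3-ol | C=C[C@](C)(O)CCC=C(C)C | starting material
2 | triethyl{[(3R)-3,7-dimethylocta-1,6-dien-3-yl]oxy}silane | C=C[C@](C)(O[Si](CC)(CC)CC)CCC=C(C)C | intermediate
3 | 9-{(3S)-3,7-dimethyl-3-[(triethylsilyl)oxy]oct-6-en-1-yl}-9-borabicyclo[3.3.1]nonane (same spatial arrangement as 2; descriptor changes by CIP priority only) | C1CC2CCCC(C1)B2CC[C@](C)(O[Si](CC)(CC)CC)CCC=C(C)C | intermediate (not isolated)
4 | (3R)-3,7-dimethyl-3-[(triethylsilyl)oxy]oct-6-en-1-ol | OCC[C@](C)(O[Si](CC)(CC)CC)CCC=C(C)C | intermediate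
5 | (3R)-3,7-dimethyl-3-[(triethylsilyl)oxy]oct-6-enal | O=CC[C@](C)(O[Si](CC)(CC)CC)CCC=C(C)C | intermediate (not isolated)
6 | (3R)-3,7-dimethyl-3-[(triethylsilyl)oxy]oct-6-enoic acid | OC(=O)C[C@](C)(O[Si](CC)(CC)CC)CCC=C(C)C | intermediate
7 | (3R)-3,7-dimethyl-3-[(triethylsilyl)oxy]oct-6-enoyl chloride | ClC(=O)C[C@](C)(O[Si](CC)(CC)CC)CCC=C(C)C | intermediate (not isolated)
8 | (3R)-3,7-dimethyl-3-[(triethylsilyl)oxy]octa-1,6-dien-1-one (ketene) | O=C=C[C@](C)(O[Si](CC)(CC)CC)CCC=C(C)C | intermediate (not isolated)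
9 | (1R,2R,5R)-2,7,7-trimethyl-2-[(triethylsilyl)oxy]bicyclo[3.1.1]heptan-6-one (silyloxy group syn to the CMe2 bridge) | O=C1[C@H]2[C@](C)(O[Si](CC)(CC)CC)CC[C@@H]1C2(C)C | intermediate
10 | (1R,2R,5R)-2,8,8-trimethyl-2-[(triethylsilyl)oxy]-6-oxabicyclo[3.2.1]octan-7-one | O=C1O[C@@H]2CC[C@@](C)(O[Si](CC)(CC)CC)[C@H]1C2(C)C | intermediate
11 | (1R,3S,4R)-3-(hydroxymethyl)-2,2,4-trimethyl-4-[(triethylsilyl)oxy]cyclohexan-1-ol (OH and CH2OH cis; OSiEt3 trans to both) | OC[C@H]1[C@](C)(O[Si](CC)(CC)CC)CC[C@@H](O)C1(C)C | intermediate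
12 | (1R,2S,4R)-2-(hydroxymethyl)-1,3,3-trimethylcyclohexane-1,4-diol | OC[C@H]1[C@](C)(O)CC[C@@H](O)C1(C)C | intermediate (not isolated)
13 | [(1S,2S,4R)-1,3,3-trimethyl-7-oxabicyclo[2.2.1]heptan-2-yl]methanol (CH2OH exo, syn to the oxygen bridge) | OC[C@@H]1C(C)(C)[C@H]2CC[C@]1(C)O2 | intermediate
14 | 1-(trimethylsilyl)propyne | CC#C[Si](C)(C)C | starting material
15 | [(1S,2S,4R)-1,3,3-trimethyl-7-oxabicyclo[2.2.1]heptan-2-yl]methyl trifluoromethanesulfonate | FC(F)(F)S(=O)(=O)OC[C@@H]1C(C)(C)[C@H]2CC[C@]1(C)O2 | intermediate (not isolated)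
16 | [3-(trimethylsilyl)prop-2-yn-1-yl]lithium | [Li]CC#C[Si](C)(C)C | intermediate (not isolated)
17 | trimethyl{4-[(1S,2R,4R)-1,3,3-trimethyl-7-oxabicyclo[2.2.1]heptan-2-yl]but-1-yn-1-yl}silane | C[Si](C)(C)C#CCC[C@@H]1C(C)(C)[C@H]2CC[C@]1(C)O2 | intermediate (not isolated)
18 | (1S,2R,4R)-2-(but-3-yn-1-yl)-1,3,3-trimethyl-7-oxabicyclo[2.2.1]heptane | C#CCC[C@@H]1C(C)(C)[C@H]2CC[C@]1(C)O2 | intermediate
19 | methyl 3-(bromomethyl)-4-methoxybenzoate | COC(=O)c1ccc(OC)c(CBr)c1 | starting material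
20 | dimethyl{(1E)-2-methyl-4-[(1S,2R,4R)-1,3,3-trimethyl-7-oxabicyclo[2.2.1]heptan-2-yl]but-1-en-1-yl}alumane | C[Al](C)/C=C(\C)CC[C@@H]1C(C)(C)[C@H]2CC[C@]1(C)O2 | intermediate (not isolated)
21 | methyl 4-methoxy-3-{(2E)-3-methyl-5-[(1S,2R,4R)-1,3,3-trimethyl-7-oxabicyclo[2.2.1]heptan-2-yl]pent-2-en-1-yl}benzoate | C/C(=C\Cc1cc(C(=O)OC)ccc1OC)CC[C@@H]1C(C)(C)[C@H]2CC[C@]1(C)O2 | intermediate
22 | 4-methoxy-3-{(2E)-3-methyl-5-[(1S,2R,4R)-1,3,3-trimethyl-7-oxabicyclo[2.2.1]heptan-2-yl]pent-2-en-1-yl}benzoic acid (present as its sodium salt) | C/C(=C\Cc1cc(C(=O)O)ccc1OC)CC[C@@H]1C(C)(C)[C@H]2CC[C@]1(C)O2 | intermediate (not isolated)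
23 | 4-hydroxy-3-{(2E)-3-methyl-5-[(1S,2R,4R)-1,3,3-trimethyl-7-oxabicyclo[2.2.1]heptan-2-yl]pent-2-en-1-yl}benzoic acid | C/C(=C\Cc1cc(C(=O)O)ccc1O)CC[C@@H]1C(C)(C)[C@H]2CC[C@]1(C)O2 | target

## Step count and risks

Total steps: 10. Longest linear sequence: 10 (steps 1–10; 14 and 19 are bought).

**Step 4, the [2+2] cycloaddition.** Simple alkylketenes can dimerise, the β-silyloxy group may be lost, and the facial preference (silyloxy versus methyl next to the CMe2 bridge) is only modest. The step works only if the right diastereomer can be obtained pure, because the other diastereomer would lead to the enantiomer of the target. The fallback sets out from acid chloride 7 and comes back at 9. Acid chloride 7 is quenched with dimethylamine to give (3R)-N,N,3,7-tetramethyl-3-[(triethylsilyl)oxy]oct-6-enamide F1. Tf2O and 2,6-di-tert-butyl-4-methylpyridine in 1,2-dichloroethane convert it into the much more electrophilic keteniminium triflate F2. This closes the same ring at or below 80 °C to the cyclobutaniminium triflate F3, and aqueous NaHCO3 hydrolysis gives 9.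

**Step 5, the Baeyer–Villiger regiochemistry.** Both migrating carbons are bridgehead methines, so the choice rests only on the inductive effect of the β-silyloxy group. The fallback sets out from 9 and comes back at 12. HF·pyridine removes the silyl group to give (1R,2R,5R)-2-hydroxy-2,7,7-trimethylbicyclo[3.1.1]heptan-6-one F4. Ac2O with DMAP gives the tertiary acetate (1R,2R,5R)-2,7,7-trimethyl-6-oxobicyclo[3.1.1]heptan-2-yl acetate F5, whose stronger electron withdrawal further disfavours migration of the neighbouring bridgehead. mCPBA then gives (1R,2R,5R)-2,8,8-trimethyl-7-oxo-6-oxabicyclo[3.2.1]octan-2-yl acetate F6. LiAlH4 reduces the lactone and cleaves the acetate in one operation to give triol 12, which is closed with TsOH as in step 7.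

**Step 8, displacement at the hindered primary triflate.** The CH2 carbon sits on a ring carbon flanked by two quaternary centres, so the SN2 reaction may be slow or the triflate may rearrange. The fallback sets out from 13 and comes back at 18; it moves the displacement one carbon further out, where it is unhindered. Swern oxidation gives (1S,2R,4R)-1,3,3-trimethyl-7-oxabicyclo[2.2.1]heptane-2-carbaldehyde F7, which is used at once with Ph3P=CH2 to give (1S,2R,4R)-2-ethenyl-1,3,3-trimethyl-7-oxabicyclo[2.2.1]heptane F8. 9-BBN gives the alkylborane F9, and NaOH/H2O2 gives 2-[(1S,2R,4R)-1,3,3-trimethyl-7-oxabicyclo[2.2.1]heptan-2-yl]ethan-1-ol F10. I2, PPh3 and imidazole give (1S,2R,4R)-2-(2-iodoethyl)-1,3,3-trimethyl-7-oxabicyclo[2.2.1]heptane F11. LiC≡CH·H2NCH2CH2NH2 in DMSO then gives 18.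

## Further compounds

F1 | step 4 | (3R)-N,N,3,7-tetramethyl-3-[(triethylsilyl)oxy]oct-6-enamide | CN(C)C(=O)C[C@](C)(O[Si](CC)(CC)CC)CCC=C(C)C
F2 | step 4 | N-{(3R)-3,7-dimethyl-3-[(triethylsilyl)oxy]octa-1,6-dien-1-ylidene}-N-methylmethanaminium trifluoromethanesulfonate | C[N+](C)=C=C[C@](C)(O[Si](CC)(CC)CC)CCC=C(C)C.[O-]S(=O)(=O)C(F)(F)F
F3 | step 4 | N-methyl-N-{(1S,2R,5R)-2,7,7-trimethyl-2-[(triethylsilyl)oxy]bicyclo[3.1.1]heptan-6-ylidene}methanaminium trifluoromethanesulfonate | C[N+](C)=C1[C@H]2[C@](C)(O[Si](CC)(CC)CC)CC[C@@H]1C2(C)C.[O-]S(=O)(=O)C(F)(F)F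
F4 | step 5 | (1R,2R,5R)-2-hydroxy-2,7,7-trimethylbicyclo[3.1.1]heptan-6-one | O=C1[C@H]2[C@](C)(O)CC[C@@H]1C2(C)C
F5 | step 5 | (1R,2R,5R)-2,7,7-trimethyl-6-oxobicyclo[3.1.1]heptan-2-yl acetate | O=C1[C@H]2[C@](C)(OC(C)=O)CC[C@@H]1C2(C)C
F6 | step 5 | (1R,2R,5R)-2,8,8-trimethyl-7-oxo-6-oxabicyclo[3.2.1]octan-2-yl acetate | O=C1O[C@@H]2CC[C@@](C)(OC(C)=O)[C@H]1C2(C)C
F7 | step 8 | (1S,2R,4R)-1,3,3-trimethyl-7-oxabicyclo[2.2.1]heptane-2-carbaldehyde | O=C[C@@H]1C(C)(C)[C@H]2CC[C@]1(C)O2
F8 | step 8 | (1S,2R,4R)-2-ethenyl-1,3,3-trimethyl-7-oxabicyclo[2.2.1]heptane | C=C[C@@H]1C(C)(C)[C@H]2CC[C@]1(C)O2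
F9 | step 8 | 9-{2-[(1S,2R,4R)-1,3,3-trimethyl-7-oxabicyclo[2.2.1]heptan-2-yl]ethyl}-9-borabicyclo[3.3.1]nonane | C1CC2CCCC(C1)B2CC[C@@H]1C(C)(C)[C@H]2CC[C@]1(C)O2
F10 | step 8 | 2-[(1S,2R,4R)-1,3,3-trimethyl-7-oxabicyclo[2.2.1]heptan-2-yl]ethan-1-ol | OCC[C@@H]1C(C)(C)[C@H]2CC[C@]1(C)O2
F11 | step 8 | (1S,2R,4R)-2-(2-iodoethyl)-1,3,3-trimethyl-7-oxabicyclo[2.2.1]heptane | ICC[C@@H]1C(C)(C)[C@H]2CC[C@]1(C)O2
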